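## Retrosynthetic overview
1. The tertiary C3''–OH bond is made last: target ⇒ xanthoangelol + water. A site- and enantioface-selective Markovnikov hydration of the arene-proximal alkene sets the only stereocentre, (R).
2. Enone Cα=Cβ: xanthoangelol ⇒ 3-geranyl-2,4-dihydroxyacetophenone + 4-hydroxybenzaldehyde (Claisen–Schmidt condensation).
3. Aryl C3–C1'': ⇒ 2,4-dihydroxyacetophenone + geranyl bromide (C-allylation of the resorcinolate).
4. No ring is formed. Both benzene rings are bought intact and no protecting groups are used.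

Assumption: the [C@@] centre is read as (3R) in the side chain (OH > CH2CH2Ar > homoprenyl > CH3), and a Re-face-selective hydratase variant is taken to be obtainable from a focused mutant library.

## Route

Step 1
Reactants: 1 2,4-dihydroxyacetophenone; 2 geranyl bromide
Product: 3 3-geranyl-2,4-dihydroxyacetophenone
Conditions: KOH (1 equiv), MeOH, 0 °C to rt, 16 h
Reagents that add atoms: none
Why: This is C-allylation of an ambident phenoxide, in which the protic solvent H-bonds the phenoxide oxygens so the soft allylic bromide is attacked in SN2 fashion by C3, the carbon activated by both oxygens, the E-alkene is untouched, and no stereocentre is formed.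

Step 2
Reactants: 3 3-geranyl-2,4-dihydroxyacetophenone; 4 4-hydroxybenzaldehyde
Product: 6 xanthoangelol, via beta-hydroxy ketone 5 (not isolated)
Conditions: KOH (50% aq, 15 equiv), EtOH, N2, rt, 48 h; then 1 M HCl, 0 °C, to pH 5
Reagents that add atoms: none
Why: In this Claisen–Schmidt condensation the methyl ketone enolate adds to the non-enolisable aldehyde and E1cB loss of water gives the thermodynamic E-enone, the geranyl chain is inert to base, and cold acidification avoids flavanone closure.

Step 3
Reactants: 6 xanthoangelol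
Product: 7 (2E)-1-{2,4-dihydroxy-3-[(3R)-3-hydroxy-3,7-dimethyloct-6-en-1-yl]phenyl}-3-(4-hydroxyphenyl)prop-2-en-1-one
Conditions: engineered kievitone hydratase (tunnel-opened variant, secreted from Pichia, cell-free), 50 mM citrate buffer pH 6.0, DMSO (10% v/v), HP-β-cyclodextrin, 35 °C, dark, 24 h
Reagents that add atoms: water, O
Why: Proposed new method: site- and enantioface-selective enzymatic Markovnikov hydration of a geranyl side chain, in which a cofactor-free prenylphenol hydratase binds the 3-alkenyl-2,4-dihydroxyaroyl motif that 6 shares with the enzyme's known chalcone substrate xanthohumol, a general-acid residue protonates C2'' while an enzyme-held water adds anti to the developing tertiary cation at C3'' (asynchronous, with no free cation, so neither polyene cyclisation nor chroman closure by the flanking phenols, which are tied up in H-bonds to the carbonyl and the protein, can compete), the pocket that seats the E-methyl of a dimethylallyl group is opened by small-residue substitutions into a dry hydrophobic tunnel that holds the homoprenyl arm and keeps C6''=C7'' away from the acid/water pair (site selectivity), and because only the arm fits the tunnel and only the methyl fits the small pocket a single alkene face meets the water, so attack on the Re face of C3'' gives the (3R)-carbinol with the variant chosen by chiral HPLC for this sense; closest known reaction type: kievitone hydratase hydration of achiral dimethylallyl groups on prenylated isoflavonoids and chalcones, and the terpene hydration by linalool dehydratase-isomerase that sets a tertiary carbinol centre.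

## Compound list
1 | 1-(2,4-dihydroxyphenyl)ethanone (2,4-dihydroxyacetophenone) | CC(=O)c1ccc(O)cc1O | starting material
2 | geranyl bromide, (2E)-1-bromo-3,7-dimethylocta-2,6-diene | CC(C)=CCC/C(C)=C/CBr | starting material
3 | 1-{3-[(2E)-3,7-dimethylocta-2,6-dien-1-yl]-2,4-dihydroxyphenyl}ethanone | CC(C)=CCC/C(C)=C/Cc1c(O)ccc(C(C)=O)c1O | intermediate
4 | 4-hydroxybenzaldehyde | O=Cc1ccc(O)cc1 | starting material
5 | 1-{3-[(2E)-3,7-dimethylocta-2,6-dien-1-yl]-2,4-dihydroxyphenyl}-3-hydroxy-3-(4-hydroxyphenyl)propan-1-one (racemic carbinol, lost on dehydration; not isolated) | CC(C)=CCC/C(C)=C/Cc1c(O)ccc(C(=O)CC(O)c2ccc(O)cc2)c1O | intermediate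
6 | xanthoangelol, (2E)-1-{3-[(2E)-3,7-dimethylocta-2,6-dien-1-yl]-2,4-dihydroxyphenyl}-3-(4-hydroxyphenyl)prop-2-en-1-one | CC(C)=CCC/C(C)=C/Cc1c(O)ccc(C(=O)/C=C/c2ccc(O)cc2)c1O | intermediate
7 | (2E)-1-{2,4-dihydroxy-3-[(3R)-3-hydroxy-3,7-dimethyloct-6-en-1-yl]phenyl}-3-(4-hydroxyphenyl)prop-2-en-1-one | CC(C)=CCC[C@@](C)(O)CCc1c(O)ccc(C(=O)/C=C/c2ccc(O)cc2)c1O | target

## Step count
- Total step count: 3
- Longest linear sequence: 3

## Steps most likely to fail

**Step 3 (the new hydration).**
- Risks: the enzyme may not accept the C10 chain. The facial sense and level of selectivity are unknown before screening. Compound 6 is poorly soluble. The chalcone may drift slowly to the flavanone.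
- Fallback: known chemistry that takes the carbinol centre from the chiral pool instead of creating it. It sets out from 1 and comes back to the route at 7.
- Iodination of 1 between the two hydroxyl groups (I2, HIO3, aq EtOH, rt) gives 1-(2,4-dihydroxy-3-iodophenyl)ethanone F1. MOMCl/NaH in DMF converts it into 1-[3-iodo-2,4-bis(methoxymethoxy)phenyl]ethanone F2.
- Purchased (R)-(-)-linalool F3 is hydroborated at its vinyl group only (9-BBN, THF, 0 °C to rt) to the B-alkyl-9-BBN adduct F4. This is coupled without isolation with F2 (B-alkyl Suzuki–Miyaura coupling: Pd(OAc)2, SPhos, K3PO4, THF/H2O, 60 °C) to give 1-{3-[(3R)-3-hydroxy-3,7-dimethyloct-6-en-1-yl]-2,4-bis(methoxymethoxy)phenyl}ethanone F5.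
- Claisen–Schmidt condensation of F5 with 4 (KOH, EtOH/H2O, rt) runs through the beta-hydroxy ketone F6 to the bis-MOM chalcone F7. NaHSO4 on silica (wet CH2Cl2, rt) then removes both phenolic MOM groups without ionising the tertiary alcohol and gives 7.

**Step 1 (C- versus O-alkylation).**
- Risks: O-geranyl, C5 and bis-alkylated products compete. About 30–40% of 3 is realistic.
- Fallback: O-alkylation followed by rearrangement. It sets out from 1 and comes back at 3.
- The free 4-OH is masked (MOMCl, K2CO3, acetone) to give 1-[2-hydroxy-4-(methoxymethoxy)phenyl]ethanone F8. The chelated 2-OH is then O-alkylated with 2 (K2CO3, DMF, 60 °C) to the 2-O-geranyl ether F9.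
- Montmorillonite K10 (CH2Cl2, 0 °C to rt) moves the geranyl group by a [1,3]-shift to the only free ortho carbon, giving 1-{3-[(2E)-3,7-dimethylocta-2,6-dien-1-yl]-2-hydroxy-4-(methoxymethoxy)phenyl}ethanone F10. Brief HCl/MeOH releases 3.

**Step 2 (unprotected Claisen–Schmidt).**
- Risks: the polyanionic partners react sluggishly, conversion may be incomplete, and flavanone may form on work-up.
- Fallback: a protecting-group strategy. It sets out from 3 and 4 and comes back at 6.
- Compound 3 is converted (MOMCl, NaH, DMF) into the bis-MOM ketone F11, and 4 (MOMCl, iPr2NEt, CH2Cl2) into 4-(methoxymethoxy)benzaldehyde F12.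
- The now neutral partners condense quickly (KOH, EtOH, rt) through the beta-hydroxy ketone F13 to tris-MOM xanthoangelol F14. Short treatment with HCl in MeOH (50 °C) gives 6.

## Further compounds
F1 | step 3 | 1-(2,4-dihydroxy-3-iodophenyl)ethanone | CC(=O)c1ccc(O)c(I)c1O
F2 | step 3 | 1-[3-iodo-2,4-bis(methoxymethoxy)phenyl]ethanone | CC(=O)c1ccc(OCOC)c(I)c1OCOC
F3 | step 3 | (R)-(-)-linalool (purchased) | CC(C)=CCC[C@@](C)(O)C=C
F4 | step 3 | B-alkyl-9-BBN adduct of (R)-linalool (not isolated) | CC(C)=CCC[C@@](C)(O)CCB1C2CCCC1CCC2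
F5 | step 3 | 1-{3-[(3R)-3-hydroxy-3,7-dimethyloct-6-en-1-yl]-2,4-bis(methoxymethoxy)phenyl}ethanone | CC(C)=CCC[C@@](C)(O)CCc1c(OCOC)ccc(C(C)=O)c1OCOC
F6 | step 3 | beta-hydroxy ketone from F5 and 4 (epimers at the new carbinol, not isolated) | CC(C)=CCC[C@@](C)(O)CCc1c(OCOC)ccc(C(=O)CC(O)c2ccc(O)cc2)c1OCOC
F7 | step 3 | bis-MOM chalcone, 2',4'-bis-O-methoxymethyl ether of 7 | CC(C)=CCC[C@@](C)(O)CCc1c(OCOC)ccc(C(=O)/C=C/c2ccc(O)cc2)c1OCOC
F8 | step 1 | 1-[2-hydroxy-4-(methoxymethoxy)phenyl]ethanone | CC(=O)c1ccc(OCOC)cc1O
F9 | step 1 | 1-{2-[(2E)-3,7-dimethylocta-2,6-dien-1-yloxy]-4-(methoxymethoxy)phenyl}ethanone | CC(C)=CCC/C(C)=C/COc1cc(OCOC)ccc1C(C)=O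
F10 | step 1 | 1-{3-[(2E)-3,7-dimethylocta-2,6-dien-1-yl]-2-hydroxy-4-(methoxymethoxy)phenyl}ethanone | CC(C)=CCC/C(C)=C/Cc1c(OCOC)ccc(C(C)=O)c1O
F11 | step 2 | 1-{3-[(2E)-3,7-dimethylocta-2,6-dien-1-yl]-2,4-bis(methoxymethoxy)phenyl}ethanone | CC(C)=CCC/C(C)=C/Cc1c(OCOC)ccc(C(C)=O)c1OCOC
F12 | step 2 | 4-(methoxymethoxy)benzaldehyde | COCOc1ccc(C=O)cc1
F13 | step 2 | beta-hydroxy ketone from F11 and F12 (racemic, not isolated) | CC(C)=CCC/C(C)=C/Cc1c(OCOC)ccc(C(=O)CC(O)c2ccc(OCOC)cc2)c1OCOC
F14 | step 2 | tris-MOM xanthoangelol | CC(C)=CCC/C(C)=C/Cc1c(OCOC)ccc(C(=O)/C=C/c2ccc(OCOC)cc2)c1OCOC
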